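## Structural features

Target 22 is the (E)-dodec-2-enamide of an amine on a bicyclo[3.3.1]nonan-9-one in which ring A (C1–C2–C3–C4–C5–C9) and ring B (C1–C8–C7–C6–C5–C9) share the bridgeheads C1 and C5 and the bridging ketone C9. All seven stereocentres are contiguous on this core and read (1S,3S,4R,5S,6S,7S,8S): C1 is a tertiary bridgehead carbinol, C3 carries nitrogen, C4 a hydroxyl, C5 a hydrogen, C6 a methoxy group, and C7 and C8 form an epoxide. Nitrogen (equatorial) and the C4 hydroxyl (axial) are cis on the face of ring A that is syn to C9, called exo from here on, and the methoxy group and the epoxide oxygen are cis on the exo face of ring B. The fragile parts are the epoxide beside a tertiary α-ketol, the enoyl amide, and the C9 ketone, which cannot enolise and is open to nucleophilic C–C cleavage whenever C8 is also a carbonyl. The C4 hydroxyl and the C6 methoxy group are β to C9 yet cannot eliminate, because C5 is a bridgehead. The real difficulty is to build the bridged skeleton with an oxygenated, fully substituted bridgehead as one enantiomer and then to place nitrogen on C3 and not on C4. The key step exploits the position of C1 between C9 and C8, both of which can be carbonyl carbons, so that within ring B C1 can be the central and most electrophilic carbon of a cyclohexane-1,2,3-trione. An allylsilane hanging from C5 with silicon on C4 reaches that carbon with C2 and creates the C1–C2 bond, ring A, the bridgehead alcohol and a C3=C4 alkene in one event.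

## Logic of the disconnections

22 to 20 and 21. The amide N–C(O) bond is cut. The acyl chain holds no stereocentre, and its conjugated alkene would be a liability towards peroxide, hydrazine and oxonium reagents, so it is attached last. What remains is 20, which already contains every stereocentre. The forward step must acylate nitrogen beside two free hydroxyls, which the much greater nucleophilicity of the primary amine should secure.

20 to 19 to 18. The C3–N and C4–O bonds are cut together, after the silyl and carbamate groups, back to the C3=C4 alkene of 18. Two cis heteroatoms on the only open face are the signature of a suprafacial addition, and ring A of 18 then has no stereocentre besides the bridgeheads. The forward step must put nitrogen on C3. It is placed after ring B is finished, so that no 1,3-diketone meets aqueous base and the C4 hydroxyl never needs protection. Fluoride-labile groups on N and on O1 of 19 let one reagent unmask 20.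

18 to 17 to 16. The O–CH3 bond and both epoxide C–O bonds are cut, which leads to the allylic C6 hydroxyl and the C7=C8 alkene of 16. Only the axial C6 hydroxyl can steer an oxidant to the exo face of C7=C8. The C1 oxygen lies in the plane of that alkene and cannot tell the faces apart, and a C6 methyl ether would shield the exo face. Epoxidation must therefore precede methylation. The forward steps need chemoselectivity for the allylic alkene over C3=C4 and a methylation that is neither basic nor strongly Lewis acidic.

16 to 14 to 13 to 12 to 11. The C6–O bond is cut. 16 is the 1,3-transposed form of 14, whose C6–C7 epoxide and C8 carbonyl come from the conjugated C6=C7 double bond of 13, and 13 comes through the C8 enol silyl ether of 12 from the C8 ketone of 11. C8 is the only enolisable carbonyl, because C9 lies between quaternary C1 and bridgehead C5, so ring B is oxidised at one position only. Peroxide attack from the exo face fixes C6 for good. Ring B of 11 is unfunctionalised. The forward steps must keep peroxide and hydrazine from cleaving the 1,3-diketone around C1.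

11 to 10 (key). The C1–C2 bond is cut and ring A opened. The bridgehead hydroxyl becomes the central carbonyl of a trione, and the C3=C4 alkene becomes an allylsilane with silicon on C4. One C–C bond then creates the bicycle, both bridgehead centres, the tertiary alcohol and the alkene needed later. The forward step needs attack at C1 only, anti SE2′ geometry, and a C5 configuration that lets silicon stand axial. Worked through in three dimensions, the (4S,1′S) form of 10 is the one that leads to (1S,5R)-11 and on to 22.

10 to 9 to 8 to 7. The C1=O oxygen is removed. The free trione is a keto tautomer of a 4-substituted pyrogallol and a ready hydrate, so it cannot be stored. Its central carbonyl is therefore masked as the dimethylaminomethylidene group of 9, which is placed on the C2 methylene of 8, itself the hydrolysis product of 7. The oxidant that unmasks 10 must cleave the enamine double bond and leave the vinyl group alone.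

7 to 5 and 6. The C4–Si bond and the C5–H bond are cut, which gives 5 and 6. A catalytic conjugate silylation sets C4 absolutely, and protonation of the β-silyl enolate anti to silicon should set C5 in the relative sense that the key step needs. The design therefore does not depend on epimerisation at the trione stage, where enolisation is also the first step towards aromatisation. The forward step needs 1,4- and not 1,6-addition.

5 to 3 to 1 and 2. The C4=C5 double bond and then the C4–C5 single bond are cut by a retro-aldol condensation, which leads to 1 and 2, both bought. This demands only kinetic α′-enolisation of 1 and 1,2-addition to 2.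

## Other disconnections considered

Alternative 1: The cut is made at the C1–O and C6–O bonds of ring B. In the forward direction singlet oxygen (tetraphenylporphyrin, visible light, O2) adds across the diene termini of A2, an acetonide-protected cis-dihydrodiol that carries the protected amino-acid side chain on C1, and approaches anti to the acetonide to give the endoperoxide A1.
- In its favour: nitrogen and C3 come from an amino acid and the ring configuration from an enzymatic arene dihydroxylation. Reductive O–O cleavage of A1 would leave two cis allylic hydroxyls flanking C7=C8, so a directed epoxidation would complete the all-syn oxygen array on C1, C6, C7 and C8.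
- Against it here: A1 has no ring A. The ester carbon C4 must still be joined to C5, whose acetonide oxygen has to be sacrificed, so C4, C5 and the bridge are all created late. The C9 oxygen must be oxidised, the C6 hydroxyl methylated selectively beside the tertiary one, and a peroxide carried through several operations.
- Comparison: on ring B oxygenation and on the regiochemistry of nitrogen this alternative is the better one, since it needs no aminohydroxylation. Its cycloaddition is also mechanistically more secure than a Lewis-acid closure onto a trione. On the bridged skeleton the chosen plan is stronger, because one C–C bond gives the bicycle, both bridgeheads and the alkene. Step economy is about equal, since A2 needs a cross-coupling and the closure of ring A several redox adjustments.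

Alternative 2: The cut is made at C3–N. In the forward direction the primary carbamate A4 on the exo C4 oxygen is oxidised (PhI(OAc)2, MgO, Rh2(OAc)4) to a rhodium nitrenoid that inserts into the exo C3–H bond and gives the cis-fused oxazolidinone A3.
- In its favour: the tether guarantees nitrogen on C3 and the cis relation, with retention at carbon. The oxidant tolerates the epoxide. Ring A needs no alkene, so the bicycle could come from a plain Michael–aldol annulation that supplies the C4 hydroxyl at once.
- Against it here: the bridgehead C5–H bond and the ether C–H bonds compete for the nitrenoid. The C4 hydroxyl must be exo. A3 must be opened beside an epoxide and a ketone, which requires N-activation first. Nitrogen enters on the most advanced intermediate.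
- Comparison: on ring B and on facial control it is the equal of the chosen plan, and on regiocontrol at nitrogen it is the better one. It is longer at the end: carbamoylation, insertion, activation, opening, deprotection and acylation stand against aminohydroxylation, deprotection and acylation. Its mechanism places the riskiest C–H selectivity on the most valuable material. The chosen plan keeps this chemistry as the fallback for step 13.

Alternative 3: The cuts are made at C1–C2 and C4–C5. In the forward direction the 2-alkoxy dione A6 adds through C1 to the CH2 terminus of 2-phthalimidoacrolein A7, and a chiral amine catalyst then drives the aldol reaction of C5 with the aldehyde, which gives the keto alcohol A5.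
- In its favour: this is the shortest entry to ring A, with nitrogen on C3 and oxygen on C4 fixed by connectivity. It needs no silicon, no trione and no aminohydroxylation. The aldol product can neither dehydrate nor easily revert, because C5 is a bridgehead.
- Against it here: the absolute configuration rests on a desymmetrising aldol in which a hindered ketone must be the donor while the amine condenses first with the aldehyde. C3, which is epimerisable next to the aldehyde, and C4 must both come out exo from one reversible step. The phthalimide must later be removed beside ketones.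
- Comparison: on step economy and on regiochemistry this alternative is the better plan, and on ring B it is equal. It is weaker on absolute and relative stereocontrol, where the chosen plan relies on a catalytic asymmetric silyl addition of a known kind and on a geometric relay through the anti SE2′ transition state.

Key step: step 6

Remark: bicyclic intermediates carry the locants of the target (C1 carbinol bridgehead, C5 bridgehead CH, C9 bridging carbonyl), also where lowest-locant rules would number differently; "exo" means syn to C9.
Remark: 3-ethoxycyclohex-2-en-1-one (1) is bought as the ethyl enol ether of cyclohexane-1,3-dione.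
Remark: the descriptor at C5 changes between 11 (5R) and 13 onwards (5S) because substituent priorities change; the geometry does not.
Remark: in step 3 the enantiomer of the carbene ligand is the one that gives (S) at the silyl-bearing carbon.

## Route

Step 1
Reactants: 1 3-ethoxycyclohex-2-en-1-one; 2 acrolein
Product: 3 3-ethoxy-6-(1-hydroxyprop-2-en-1-yl)cyclohex-2-en-1-one (racemic mixture of diastereomers)
Conditions: LiN(i-Pr)2, THF, −78 °C; then 2, −78 °C; AcOH
Reagents that add atoms: none
Why: Kinetic α′-deprotonation of the vinylogous ester and aldol 1,2-addition of the lithium enolate to the enal at low temperature; both new stereocentres are destroyed in step 2.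

Step 2
Reactants: 3 3-ethoxy-6-(1-hydroxyprop-2-en-1-yl)cyclohex-2-en-1-one
Product: 5 (6E)-3-ethoxy-6-(prop-2-en-1-ylidene)cyclohex-2-en-1-one, via allylic mesylate 4 (not isolated)
Conditions: MsCl, Et3N, CH2Cl2, 0 °C; then DBU, 0 °C → rt
Reagents that add atoms: none
Why: Mesylation and E1cB elimination through the enolate complete the aldol condensation and give the conjugated exocyclic alkene; the E isomer, with the vinyl group away from the carbonyl, is the thermodynamically preferred one.

Step 3
Reactants: 5 (6E)-3-ethoxy-6-(prop-2-en-1-ylidene)cyclohex-2-en-1-one; 6 (dimethylphenylsilyl)boronic acid pinacol ester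
Product: 7 (6S)-6-[(1S)-1-(dimethylphenylsilyl)prop-2-en-1-yl]-3-ethoxycyclohex-2-en-1-one
Conditions: CuCl (5 mol %), chiral imidazolinium salt (carbene precursor, 5.5 mol %), NaOt-Bu (11 mol %), MeOH (2 equiv), THF, −78 °C
Reagents that add atoms: none
Why: Copper-catalysed enantioselective conjugate silylation: the silyl group passes from boron to the monovalent copper–carbene complex and adds to the alkene carbon β to the carbonyl (1,4-addition, as known for acyclic β-alkenyl enones), the ligand fixing (S) at the silyl carbon. Methanol protonates the copper enolate anti to the bulky silyl group (hydrogen of the silyl carbon eclipsing the enolate), which should favour the (6S) epimer required in step 6.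

Step 4
Reactants: 7 (6S)-6-[(1S)-1-(dimethylphenylsilyl)prop-2-en-1-yl]-3-ethoxycyclohex-2-en-1-one
Product: 8 (4S)-4-[(1S)-1-(dimethylphenylsilyl)prop-2-en-1-yl]cyclohexane-1,3-dione
Conditions: 0.5 M HCl, THF, 0 °C → rt
Reagents that add atoms: water, O
Why: Acid hydrolysis of the vinylogous ester; dilute aqueous acid at or below room temperature should neither protodesilylate the allylsilane nor epimerise the ring stereocentre, which is not on the enolised side of the dione.

Step 5
Reactants: 8 (4S)-4-[(1S)-1-(dimethylphenylsilyl)prop-2-en-1-yl]cyclohexane-1,3-dione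
Product: 9 (4S)-2-[(dimethylamino)methylidene]-4-[(1S)-1-(dimethylphenylsilyl)prop-2-en-1-yl]cyclohexane-1,3-dione
Conditions: Me2NCH(OMe)2, CH2Cl2, rt
Reagents that add atoms: N,N-dimethylformamide dimethyl acetal, COC(OC)N(C)C
Why: Condensation of the amide acetal at the doubly activated C2 gives the push–pull enaminone, a stable and storable latent trione that can neither hydrate nor aromatise; no stereocentre is touched.

Step 6
Reactants: 9 (4S)-2-[(dimethylamino)methylidene]-4-[(1S)-1-(dimethylphenylsilyl)prop-2-en-1-yl]cyclohexane-1,3-dione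
Product: 11 (1S,5R)-1-hydroxybicyclo[3.3.1]non-3-ene-8,9-dione, via cyclohexanetrione 10 (not isolated)
Conditions: O2, tetraphenylporphyrin (cat.), visible light, CH2Cl2, −78 °C; Ar purge; then TiCl4 (3 equiv), −78 → −40 °C; aq. NaHCO3
Reagents that add atoms: dioxygen, O=O
Why: Singlet oxygen adds to the electron-rich enamine C=C of 9 and the dioxetane fragments to DMF and the anhydrous trione 10 (oxidative enamine cleavage, a standard entry to vicinal tricarbonyls), the monosubstituted vinyl group being inert on this timescale. TiCl4 then binds the vicinal carbonyls and the alkene terminus C2 attacks the central carbonyl C1, the β-silyl cation at C3 collapsing to the C3=C4 alkene with loss of silicon; the closest known reaction type is the intramolecular Hosomi–Sakurai allylation of ketones and 1,2-diones. Ring A closes in a 6-exo-trig mode at the carbonyl with the allyl π bond inside the new ring, through a chair in which the side chain is axial on ring B and bridges C5 to C1. Anti SE2′ geometry requires the C4–Si bond perpendicular to the allyl plane and opposite to C1, that is axial on the exo face of the nascent ring A, which only the (4S) epimer at C5 can provide; the (S) silyl centre therefore selects the configuration of C5, and C1 follows because the one-carbon bridge can only reach the carbonyl face syn to the side chain. The (4S) epimer is the one delivered by step 3, while a (4R) contaminant has silicon in the ring plane, cannot close through the chair and can rejoin only through the C9 enol. The step needs three selectivities: C1 over C8 and C9 (C1 is the most electrophilic carbonyl and the only one that gives a six-membered ring), SE2′ over ene-type transfer of the C4 hydrogen (secured by the aligned C–Si bond), and closure faster than enolisation of 10, which would lead irreversibly to a 4-substituted pyrogallol; hence the neutral, dry generation and immediate use at −78 °C.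

Step 7
Reactants: 11 (1S,5R)-1-hydroxybicyclo[3.3.1]non-3-ene-8,9-dione
Product: 12 (1S,5R)-1,8-bis(triethylsilyloxy)bicyclo[3.3.1]nona-3,7-dien-9-one
Conditions: Et3SiOTf (2.5 equiv), Et3N, CH2Cl2, −78 → 0 °C
Reagents that add atoms: triethylsilyl trifluoromethanesulfonate, CC[Si](CC)(CC)OS(=O)(=O)C(F)(F)F
Why: Silyl triflate with amine base silylates the tertiary bridgehead alcohol and converts the only enolisable ketone (C8, towards C7) into its silyl enol ether (soft enolisation); C9 has no enolisable position, and capping O1 blocks α-ketol rearrangement later.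

Step 8
Reactants: 12 (1S,5R)-1,8-bis(triethylsilyloxy)bicyclo[3.3.1]nona-3,7-dien-9-one
Product: 13 (1S,5S)-1-(triethylsilyloxy)bicyclo[3.3.1]nona-3,6-diene-8,9-dione
Conditions: Pd(OAc)2 (10 mol %), O2 (1 atm), DMSO, rt
Reagents that add atoms: none
Why: Saegusa–Ito oxidation: palladation of the silyl enol ether at C7 and β-hydride elimination of a C6 hydrogen give the C6=C7 enone, with O2 returning palladium to the divalent state; the tertiary silyl ether and the isolated C3=C4 alkene are not affected.

Step 9
Reactants: 13 (1S,5S)-1-(triethylsilyloxy)bicyclo[3.3.1]nona-3,6-diene-8,9-dione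
Product: 14 (1R,5S,6S,7S)-6,7-epoxy-1-(triethylsilyloxy)bicyclo[3.3.1]non-3-ene-8,9-dione (epoxide exo)
Conditions: t-BuOOH, DBU, CH2Cl2, 0 °C
Reagents that add atoms: tert-butyl hydroperoxide, CC(C)(C)OO
Why: Weitz–Scheffer nucleophilic epoxidation: the peroxide anion adds to C6 from the exo face (axial attack, past the flat C9 carbonyl and away from ring A) and the enolate closes the epoxide on the same face, fixing C6 and C7. A bulky peroxide with an amidine base in an aprotic solvent is chosen to spare the non-enolisable 1,3-diketone from retro-Claisen cleavage.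

Step 10
Reactants: 14 (1R,5S,6S,7S)-6,7-epoxy-1-(triethylsilyloxy)bicyclo[3.3.1]non-3-ene-8,9-dione
Product: 16 (1S,5S,6R)-6-hydroxy-1-(triethylsilyloxy)bicyclo[3.3.1]nona-3,7-dien-9-one, via epoxy hydrazone 15 (not isolated)
Conditions: N2H4·H2O (2 equiv), AcOH (cat.), MeOH, 0 °C → rt
Reagents that add atoms: none
Why: Wharton transposition: hydrazone formation at the activated, less hindered C8 carbonyl, opening of the epoxide to an alkenyl diazene and loss of N2 give the C7=C8 alkene. The C6–O bond is never broken, so the exo hydroxyl is retained; C9 is shielded by quaternary C1 and by exo substituents on both sides.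

Step 11
Reactants: 16 (1S,5S,6R)-6-hydroxy-1-(triethylsilyloxy)bicyclo[3.3.1]nona-3,7-dien-9-one
Product: 17 (1S,5S,6S,7S,8S)-7,8-epoxy-6-hydroxy-1-(triethylsilyloxy)bicyclo[3.3.1]non-3-en-9-one
Conditions: VO(acac)2 (5 mol %), t-BuOOH, CH2Cl2, 0 °C → rt
Reagents that add atoms: tert-butyl hydroperoxide, CC(C)(C)OO
Why: Vanadium-catalysed hydroxyl-directed epoxidation: the axial exo C6 hydroxyl binds the vanadium peroxide and delivers oxygen to the exo face of C7=C8, cis to itself. The C3=C4 alkene, which this hydroxyl cannot reach on its exo face, should react far more slowly.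

Step 12
Reactants: 17 (1S,5S,6S,7S,8S)-7,8-epoxy-6-hydroxy-1-(triethylsilyloxy)bicyclo[3.3.1]non-3-en-9-one
Product: 18 (1S,5S,6S,7S,8S)-7,8-epoxy-6-methoxy-1-(triethylsilyloxy)bicyclo[3.3.1]non-3-en-9-one
Conditions: Me3OBF4, 1,8-bis(dimethylamino)naphthalene, 4 Å MS, CH2Cl2, 0 °C → rt
Reagents that add atoms: trimethyloxonium tetrafluoroborate, C[O+](C)C.F[B-](F)(F)F
Why: O-Methylation of a hindered secondary alcohol with an oxonium salt and a non-nucleophilic proton scavenger, conditions free of strong base that leave epoxide, ketone and silyl ether alone; C6 keeps its configuration.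

Step 13
Reactants: 18 (1S,5S,6S,7S,8S)-7,8-epoxy-6-methoxy-1-(triethylsilyloxy)bicyclo[3.3.1]non-3-en-9-one
Product: 19 2-(trimethylsilyl)ethyl N-[(1S,3S,4R,5S,6S,7S,8S)-7,8-epoxy-4-hydroxy-6-methoxy-9-oxo-1-(triethylsilyloxy)bicyclo[3.3.1]nonan-3-yl]carbamate
Conditions: Me3SiCH2CH2OC(O)NH2 (3 equiv), t-BuOCl, NaOH, K2OsO2(OH)4 (4 mol %), (DHQD)2PHAL (5 mol %), n-PrOH/H2O 1:1, rt
Reagents that add atoms: 2-(trimethylsilyl)ethyl carbamate, C[Si](C)(C)CCOC(N)=O; water, O
Why: Osmium-catalysed syn aminohydroxylation with the N-chloro carbamate salt: the imido-osmium species adds suprafacially to the exo face of C3=C4 (the endo face is closed by ring B), so N and O arrive cis and exo, the ligand serving turnover. The carbamate nitrogen is expected on C3, where it ends equatorial and remote from the branched bridgehead, and oxygen on the axial, more hindered C4; no 1,3-diketone is present at this stage to suffer from the aqueous base.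

Step 14
Reactants: 19 2-(trimethylsilyl)ethyl N-[(1S,3S,4R,5S,6S,7S,8S)-7,8-epoxy-4-hydroxy-6-methoxy-9-oxo-1-(triethylsilyloxy)bicyclo[3.3.1]nonan-3-yl]carbamate
Product: 20 (1S,3S,4R,5S,6S,7S,8S)-3-amino-7,8-epoxy-1,4-dihydroxy-6-methoxybicyclo[3.3.1]nonan-9-one
Conditions: Bu4NF (4 equiv), AcOH (2 equiv), THF, 0 °C → rt
Reagents that add atoms: none
Why: Fluoride cleaves the triethylsilyl ether and triggers β-elimination of the 2-(trimethylsilyl)ethyl carbamate (ethene and CO2 lost), releasing the amine; buffering with acetic acid guards the α-ketol and the epoxide against base, and no stereocentre is involved.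

Step 15
Reactants: 20 (1S,3S,4R,5S,6S,7S,8S)-3-amino-7,8-epoxy-1,4-dihydroxy-6-methoxybicyclo[3.3.1]nonan-9-one; 21 (2E)-dodec-2-enoic acid
Product: 22 (2E)-N-[(1S,3S,4R,5S,6S,7S,8S)-7,8-epoxy-1,4-dihydroxy-6-methoxy-9-oxobicyclo[3.3.1]nonan-3-yl]dodec-2-enamide
Conditions: EDC·HCl, 1-hydroxybenzotriazole, i-Pr2NEt, CH2Cl2, 0 °C → rt
Reagents that add atoms: none
Why: Carbodiimide and hydroxybenzotriazole amide coupling; the primary amine is acylated much faster than the secondary and tertiary hydroxyls, and the active ester does not isomerise the E-enoyl unit.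

## Compound list

1 | 3-ethoxycyclohex-2-en-1-one | CCOC1=CC(=O)CCC1 | starting material
2 | acrolein (prop-2-enal) | C=CC=O | starting material
3 | 3-ethoxy-6-(1-hydroxyprop-2-en-1-yl)cyclohex-2-en-1-one (racemic, both diastereomers) | CCOC1=CC(=O)C(CC1)C(O)C=C | intermediate
4 | 1-(4-ethoxy-2-oxocyclohex-3-en-1-yl)prop-2-en-1-yl methanesulfonate | CCOC1=CC(=O)C(CC1)C(OS(C)(=O)=O)C=C | intermediate (not isolated)
5 | (6E)-3-ethoxy-6-(prop-2-en-1-ylidene)cyclohex-2-en-1-one | CCOC1=CC(=O)/C(CC1)=C/C=C | intermediate
6 | (dimethylphenylsilyl)boronic acid pinacol ester | CC1(C)OB(OC1(C)C)[Si](C)(C)c1ccccc1 | starting material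
7 | (6S)-6-[(1S)-1-(dimethylphenylsilyl)prop-2-en-1-yl]-3-ethoxycyclohex-2-en-1-one | C=C[C@H]([Si](C)(C)c1ccccc1)[C@H]1CCC(OCC)=CC1=O | intermediate
8 | (4S)-4-[(1S)-1-(dimethylphenylsilyl)prop-2-en-1-yl]cyclohexane-1,3-dione | C=C[C@H]([Si](C)(C)c1ccccc1)[C@H]1CCC(=O)CC1=O | intermediate
9 | (4S)-2-[(dimethylamino)methylidene]-4-[(1S)-1-(dimethylphenylsilyl)prop-2-en-1-yl]cyclohexane-1,3-dione | C=C[C@H]([Si](C)(C)c1ccccc1)[C@H]1CCC(=O)C(=CN(C)C)C1=O | intermediate
10 | (4S)-4-[(1S)-1-(dimethylphenylsilyl)prop-2-en-1-yl]cyclohexane-1,2,3-trione | C=C[C@H]([Si](C)(C)c1ccccc1)[C@H]1CCC(=O)C(=O)C1=O | intermediate (not isolated)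
11 | (1S,5R)-1-hydroxybicyclo[3.3.1]non-3-ene-8,9-dione | C1C[C@@]2(O)C(=O)[C@@H](C=1)CCC2=O | intermediate
12 | (1S,5R)-1,8-bis(triethylsilyloxy)bicyclo[3.3.1]nona-3,7-dien-9-one | C1C[C@@]2(O[Si](CC)(CC)CC)C(=O)[C@@H](C=1)CC=C2O[Si](CC)(CC)CC | intermediate
13 | (1S,5S)-1-(triethylsilyloxy)bicyclo[3.3.1]nona-3,6-diene-8,9-dione | C1C[C@@]2(O[Si](CC)(CC)CC)C(=O)[C@@H](C=1)C=CC2=O | intermediate
14 | (1R,5S,6S,7S)-6,7-epoxy-1-(triethylsilyloxy)bicyclo[3.3.1]non-3-ene-8,9-dione (epoxide exo) | C1C[C@@]2(O[Si](CC)(CC)CC)C(=O)[C@@H](C=1)[C@@H]1O[C@@H]1C2=O | intermediate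
15 | (1S,5S,6S,7R)-6,7-epoxy-8-hydrazinylidene-1-(triethylsilyloxy)bicyclo[3.3.1]non-3-en-9-one | C1C[C@@]2(O[Si](CC)(CC)CC)C(=O)[C@@H](C=1)[C@@H]1O[C@@H]1C2=NN | intermediate (not isolated)
16 | (1S,5S,6R)-6-hydroxy-1-(triethylsilyloxy)bicyclo[3.3.1]nona-3,7-dien-9-one (hydroxyl exo) | C1C[C@@]2(O[Si](CC)(CC)CC)C(=O)[C@@H](C=1)[C@H](O)C=C2 | intermediate
17 | (1S,5S,6S,7S,8S)-7,8-epoxy-6-hydroxy-1-(triethylsilyloxy)bicyclo[3.3.1]non-3-en-9-one | C1C[C@@]2(O[Si](CC)(CC)CC)C(=O)[C@@H](C=1)[C@H](O)[C@@H]1O[C@@H]12 | intermediate
18 | (1S,5S,6S,7S,8S)-7,8-epoxy-6-methoxy-1-(triethylsilyloxy)bicyclo[3.3.1]non-3-en-9-one | C1C[C@@]2(O[Si](CC)(CC)CC)C(=O)[C@@H](C=1)[C@H](OC)[C@@H]1O[C@@H]12 | intermediate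
19 | 2-(trimethylsilyl)ethyl N-[(1S,3S,4R,5S,6S,7S,8S)-7,8-epoxy-4-hydroxy-6-methoxy-9-oxo-1-(triethylsilyloxy)bicyclo[3.3.1]nonan-3-yl]carbamate | C[Si](C)(C)CCOC(=O)N[C@H]1C[C@@]2(O[Si](CC)(CC)CC)C(=O)[C@@H]([C@H]1O)[C@H](OC)[C@@H]1O[C@@H]12 | intermediate
20 | (1S,3S,4R,5S,6S,7S,8S)-3-amino-7,8-epoxy-1,4-dihydroxy-6-methoxybicyclo[3.3.1]nonan-9-one | N[C@H]1C[C@@]2(O)C(=O)[C@@H]([C@H]1O)[C@H](OC)[C@@H]1O[C@@H]12 | intermediate
21 | (2E)-dodec-2-enoic acid | CCCCCCCCC/C=C/C(=O)O | starting material
22 | (2E)-N-[(1S,3S,4R,5S,6S,7S,8S)-7,8-epoxy-1,4-dihydroxy-6-methoxy-9-oxobicyclo[3.3.1]nonan-3-yl]dodec-2-enamide | CCCCCCCCC/C=C/C(=O)N[C@H]1C[C@@]2(O)C(=O)[C@@H]([C@H]1O)[C@H](OC)[C@@H]1O[C@@H]12 | target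

## Step count and least certain steps

Total: 15 steps. Longest linear sequence: 15 steps (1 to 22); 2, 6 and 21 are used as bought.

**Step 6 (key step).** The most likely failure is enolisation of 10 under the Lewis acid towards C5 or C7, followed by tautomerisation to an aromatic triol, because the trione is a keto tautomer of a pyrogallol. Protodesilylation by adventitious acid is the second risk, and a (4R) epimer that cannot close would be lost.
Fallback (sets out from 1 and 2, returns at 11): the allylsilane is given up and ring A is closed by a Michael–aldol annulation. Hydrolysis of 1 with 1 M HCl in THF gives cyclohexane-1,3-dione F1, which can equally be bought. Diazo transfer with 4-acetamidobenzenesulfonyl azide and Et3N in MeCN gives 2-diazocyclohexane-1,3-dione F2. Rh2(OAc)4-catalysed O–H insertion into 4-methoxybenzyl alcohol then gives 2-[(4-methoxybenzyl)oxy]cyclohexane-1,3-dione F3. Et3N-catalysed Michael addition of F3 through C2 to 2 gives 3-{1-[(4-methoxybenzyl)oxy]-2,6-dioxocyclohexyl}propanal F4. An intramolecular aldol reaction (pyrrolidine, AcOH, CH2Cl2) closes it to racemic 4-hydroxy-1-[(4-methoxybenzyl)oxy]bicyclo[3.3.1]nonane-8,9-dione F5, a mixture of C4 epimers. Syn dehydration with the Burgess reagent in warm toluene serves both epimers and can only run towards C3, since C5 is a bridgehead; it gives racemic 1-[(4-methoxybenzyl)oxy]bicyclo[3.3.1]non-3-ene-8,9-dione F6. Chromatography on a chiral stationary phase then delivers (1S,5R)-1-[(4-methoxybenzyl)oxy]bicyclo[3.3.1]non-3-ene-8,9-dione F7. DDQ in wet CH2Cl2 cleaves the benzylic ether of F7 and returns to 11.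

**Step 3.** The likely failure is delivery of silicon to the unhindered terminal carbon of the dienone (1,6-addition), which would give the wrong allylsilane, or poor face selectivity on this exocyclic, vinylogous-ester acceptor.
Fallback (sets out from 1 and 2, returns at 7): the vinyl group is masked so that only 1,4-addition is possible. Conjugate addition of benzeneselenol to 2 gives 3-(phenylselanyl)propanal F8. The lithium enolate of 1 adds to it under the conditions of step 1 and gives 3-ethoxy-6-[1-hydroxy-3-(phenylselanyl)propyl]cyclohex-2-en-1-one F9. Mesylation gives 1-(4-ethoxy-2-oxocyclohex-3-en-1-yl)-3-(phenylselanyl)propyl methanesulfonate F10, which DBU eliminates to (6E)-3-ethoxy-6-[3-(phenylselanyl)propylidene]cyclohex-2-en-1-one F11. The copper-catalysed silylation of step 3, now on a simple β-alkyl enone, gives (6S)-6-[(1S)-1-(dimethylphenylsilyl)-3-(phenylselanyl)propyl]-3-ethoxycyclohex-2-en-1-one F12. H2O2 with pyridine in CH2Cl2 at 0 °C gives (6S)-6-[(1S)-1-(dimethylphenylsilyl)-3-(phenylseleninyl)propyl]-3-ethoxycyclohex-2-en-1-one F13. Syn elimination of the selenoxide on warming to room temperature unveils the terminal alkene and returns to 7.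

**Step 10.** The likely failure is condensation of hydrazine with C9, or nucleophilic cleavage of the 1,3-diketone around C1, in competition with hydrazone formation at C8.
Fallback (sets out from 14, returns at 16): the transposition is done by radical fragmentation instead of through a hydrazone. NaBH4 with CeCl3·7H2O in MeOH at −78 °C reduces the more accessible, epoxide-activated C8 carbonyl to 6,7-epoxy-8-hydroxy-1-(triethylsilyloxy)bicyclo[3.3.1]non-3-en-9-one F14, either C8 epimer of which serves. 1,1′-Thiocarbonyldiimidazole converts it into O-[6,7-epoxy-9-oxo-1-(triethylsilyloxy)bicyclo[3.3.1]non-3-en-8-yl] 1H-imidazole-1-carbothioate F15. Bu3SnH and azobisisobutyronitrile in toluene at 80 °C generate the C8 radical, which opens the adjacent epoxide; hydrogen transfer to the C6 alkoxy radical returns to 16.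

**Step 13.** The likely failure is poor regioselectivity, with part of the nitrogen ending on C4, because the two alkene carbons differ only by the branching of their neighbours.
Fallback (sets out from 18, returns at 19): nitrogen is tethered to the C4 oxygen and delivered to C3 by C–H insertion.
- A singlet-oxygen ene reaction on the exo face (O2, tetraphenylporphyrin, visible light) can abstract only a C2 hydrogen, since C5 is a bridgehead. It gives 7,8-epoxy-4-exo-hydroperoxy-6-methoxy-1-(triethylsilyloxy)bicyclo[3.3.1]non-2-en-9-one F16.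
- PPh3 reduces the hydroperoxide to 7,8-epoxy-4-exo-hydroxy-6-methoxy-1-(triethylsilyloxy)bicyclo[3.3.1]non-2-en-9-one F17.
- H2 over Pd/C in EtOAc gives 7,8-epoxy-4-exo-hydroxy-6-methoxy-1-(triethylsilyloxy)bicyclo[3.3.1]nonan-9-one F18.
- Cl3CC(O)NCO in CH2Cl2 gives 7,8-epoxy-6-methoxy-9-oxo-1-(triethylsilyloxy)bicyclo[3.3.1]nonan-4-exo-yl N-(trichloroacetyl)carbamate F19.
- K2CO3 in MeOH converts it into 7,8-epoxy-6-methoxy-9-oxo-1-(triethylsilyloxy)bicyclo[3.3.1]nonan-4-exo-yl carbamate F20.
- Rh2(OAc)4, PhI(OAc)2 and MgO in CH2Cl2 effect nitrene insertion into the exo C3–H bond with retention. The product is the cis-fused oxazolidin-2-one of the 7,8-epoxy-6-methoxy-1-(triethylsilyloxy)bicyclo[3.3.1]nonan-9-one core F21.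
- 2-(Trimethylsilyl)ethyl 4-nitrophenyl carbonate with Et3N and 4-(dimethylamino)pyridine gives its N-[2-(trimethylsilyl)ethoxycarbonyl] derivative F22.
- Cs2CO3 in MeOH opens the ring of F22 at the endocyclic carbonyl and returns to 19.

## Further compounds

F1 | step 6 | cyclohexane-1,3-dione | O=C1CCCC(=O)C1
F2 | step 6 | 2-diazocyclohexane-1,3-dione | [N-]=[N+]=C1C(=O)CCCC1=O
F3 | step 6 | 2-[(4-methoxybenzyl)oxy]cyclohexane-1,3-dione | O=C1CCCC(=O)C1OCc1ccc(OC)cc1
F4 | step 6 | 3-{1-[(4-methoxybenzyl)oxy]-2,6-dioxocyclohexyl}propanal | O=CCCC1(OCc2ccc(OC)cc2)C(=O)CCCC1=O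
F5 | step 6 | racemic 4-hydroxy-1-[(4-methoxybenzyl)oxy]bicyclo[3.3.1]nonane-8,9-dione (C4 epimers) | C1CC2(OCc3ccc(OC)cc3)C(=O)C(C1O)CCC2=O
F6 | step 6 | racemic 1-[(4-methoxybenzyl)oxy]bicyclo[3.3.1]non-3-ene-8,9-dione | C1CC2(OCc3ccc(OC)cc3)C(=O)C(C=1)CCC2=O
F7 | step 6 | (1S,5R)-1-[(4-methoxybenzyl)oxy]bicyclo[3.3.1]non-3-ene-8,9-dione | C1C[C@@]2(OCc3ccc(OC)cc3)C(=O)[C@@H](C=1)CCC2=O
F8 | step 3 | 3-(phenylselanyl)propanal | O=CCC[Se]c1ccccc1
F9 | step 3 | 3-ethoxy-6-[1-hydroxy-3-(phenylselanyl)propyl]cyclohex-2-en-1-one | CCOC1=CC(=O)C(CC1)C(O)CC[Se]c1ccccc1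
F10 | step 3 | 1-(4-ethoxy-2-oxocyclohex-3-en-1-yl)-3-(phenylselanyl)propyl methanesulfonate | CCOC1=CC(=O)C(CC1)C(OS(C)(=O)=O)CC[Se]c1ccccc1
F11 | step 3 | (6E)-3-ethoxy-6-[3-(phenylselanyl)propylidene]cyclohex-2-en-1-one | CCOC1=CC(=O)/C(CC1)=C/CC[Se]c1ccccc1
F12 | step 3 | (6S)-6-[(1S)-1-(dimethylphenylsilyl)-3-(phenylselanyl)propyl]-3-ethoxycyclohex-2-en-1-one | c1ccccc1[Se]CC[C@H]([Si](C)(C)c1ccccc1)[C@H]1CCC(OCC)=CC1=O
F13 | step 3 | (6S)-6-[(1S)-1-(dimethylphenylsilyl)-3-(phenylseleninyl)propyl]-3-ethoxycyclohex-2-en-1-one | O=[Se](c1ccccc1)CC[C@H]([Si](C)(C)c1ccccc1)[C@H]1CCC(OCC)=CC1=O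
F14 | step 10 | 6,7-epoxy-8-hydroxy-1-(triethylsilyloxy)bicyclo[3.3.1]non-3-en-9-one (C8 epimers; other centres as in 14) | C1C[C@@]2(O[Si](CC)(CC)CC)C(=O)[C@@H](C=1)[C@@H]1O[C@@H]1C2O
F15 | step 10 | O-[6,7-epoxy-9-oxo-1-(triethylsilyloxy)bicyclo[3.3.1]non-3-en-8-yl] 1H-imidazole-1-carbothioate | C1C[C@@]2(O[Si](CC)(CC)CC)C(=O)[C@@H](C=1)[C@@H]1O[C@@H]1C2OC(=S)n1ccnc1
F16 | step 13 | 7,8-epoxy-4-exo-hydroperoxy-6-methoxy-1-(triethylsilyloxy)bicyclo[3.3.1]non-2-en-9-one (other centres as in 18) | C1=C[C@@]2(O[Si](CC)(CC)CC)C(=O)[C@@H]([C@H]1OO)[C@H](OC)[C@@H]1O[C@@H]12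
F17 | step 13 | 7,8-epoxy-4-exo-hydroxy-6-methoxy-1-(triethylsilyloxy)bicyclo[3.3.1]non-2-en-9-one (other centres as in 18) | C1=C[C@@]2(O[Si](CC)(CC)CC)C(=O)[C@@H]([C@H]1O)[C@H](OC)[C@@H]1O[C@@H]12
F18 | step 13 | 7,8-epoxy-4-exo-hydroxy-6-methoxy-1-(triethylsilyloxy)bicyclo[3.3.1]nonan-9-one | C1C[C@@]2(O[Si](CC)(CC)CC)C(=O)[C@@H]([C@H]1O)[C@H](OC)[C@@H]1O[C@@H]12
F19 | step 13 | 7,8-epoxy-6-methoxy-9-oxo-1-(triethylsilyloxy)bicyclo[3.3.1]nonan-4-exo-yl N-(trichloroacetyl)carbamate | C1C[C@@]2(O[Si](CC)(CC)CC)C(=O)[C@@H]([C@H]1OC(=O)NC(=O)C(Cl)(Cl)Cl)[C@H](OC)[C@@H]1O[C@@H]12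
F20 | step 13 | 7,8-epoxy-6-methoxy-9-oxo-1-(triethylsilyloxy)bicyclo[3.3.1]nonan-4-exo-yl carbamate | C1C[C@@]2(O[Si](CC)(CC)CC)C(=O)[C@@H]([C@H]1OC(N)=O)[C@H](OC)[C@@H]1O[C@@H]12
F21 | step 13 | cis-fused (N on C3, O on C4, both exo) oxazolidin-2-one of the 7,8-epoxy-6-methoxy-1-(triethylsilyloxy)bicyclo[3.3.1]nonan-9-one core | O=C1N[C@H]2C[C@@]3(O[Si](CC)(CC)CC)C(=O)[C@@H]([C@H]2O1)[C@H](OC)[C@@H]2O[C@@H]23
F22 | step 13 | N-[2-(trimethylsilyl)ethoxycarbonyl] derivative of F21 | O=C1N(C(=O)OCC[Si](C)(C)C)[C@H]2C[C@@]3(O[Si](CC)(CC)CC)C(=O)[C@@H]([C@H]2O1)[C@H](OC)[C@@H]2O[C@@H]23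
A1 | alternative 1 | endoperoxide (2,3-dioxabicyclo[2.2.2]oct-5-ene) of A2, peroxide anti to the acetonide | COC(=O)[C@@H](NC(=O)OC(C)(C)C)C[C@]12OO[C@H](C=C1)[C@@H]1OC(C)(C)O[C@H]21
A2 | alternative 1 | methyl (2S)-2-[(tert-butoxycarbonyl)amino]-3-[cis-5,6-(isopropylidenedioxy)cyclohexa-1,3-dien-1-yl]propanoate | COC(=O)[C@@H](NC(=O)OC(C)(C)C)CC1=CC=C[C@@H]2OC(C)(C)O[C@H]12
A3 | alternative 2 | cis-fused oxazolidin-2-one (N on C3, O on C4) of the 7,8-epoxy-6-methoxy-1-(triethylsilyloxy)bicyclo[3.3.1]nonan-9-one core | O=C1N[C@H]2C[C@@]3(O[Si](CC)(CC)CC)C(=O)[C@@H]([C@H]2O1)[C@H](OC)[C@@H]2O[C@@H]23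
A4 | alternative 2 | 7,8-epoxy-6-methoxy-9-oxo-1-(triethylsilyloxy)bicyclo[3.3.1]nonan-4-exo-yl carbamate | C1C[C@@]2(O[Si](CC)(CC)CC)C(=O)[C@@H]([C@H]1OC(N)=O)[C@H](OC)[C@@H]1O[C@@H]12
A5 | alternative 3 | 4-exo-hydroxy-1-[(4-methoxybenzyl)oxy]-3-exo-phthalimidobicyclo[3.3.1]nonane-8,9-dione | O=C1c2ccccc2C(=O)N1[C@H]1C[C@@]2(OCc3ccc(OC)cc3)C(=O)[C@@H]([C@H]1O)CCC2=O
A6 | alternative 3 | 2-[(4-methoxybenzyl)oxy]cyclohexane-1,3-dione | O=C1CCCC(=O)C1OCc1ccc(OC)cc1
A7 | alternative 3 | 2-phthalimidoacrolein | O=CC(=C)N1C(=O)c2ccccc2C1=O
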